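Slowness is what we hand over at this bench: the substrate has a half-life of 3.04 min, while intermediate A takes 1.5 h and intermediate B 0.84 h.

    crystals ⇌ product, rate k1*(cs1 - [product]) while solid is left; crystals form when [product] > cs1 (cs1 = 0.18 M, k1 = 0.0072 s⁻¹)
    substrate → intermediate A (k2 = 0.0038 s⁻¹)
    intermediate B → product (k3 = 2.3 × 10⁻⁴ s⁻¹)
    intermediate A → intermediate B (k4 = 1.3 × 10⁻⁴ s⁻¹)

substrate 0.45 M; time 5.0 h

- product and crystals together at 5.0 h, in percent of the substrate charged
- concentration of product in solution at 80 min, in percent of saturation
- the change that raises the amount of product and crystals together at 5.0 h, in percent of the substrate charged most ("none" if none brings more than 2 percentage points) (delta / zeta / none)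
- amount of product and crystals together at 5.0 h, in percent of the substrate charged, after delta

- delta: doubling the solubility in step 1, all else as stated
- zeta: doubling the dissolution coefficient of step 1, all else as stated

- We count the substrate as intermediate A from the start, since its half-life is much shorter, and this leaves a chain of two slow steps.
- We work in powers of ten. D_A = 4.91 h is the decade time of intermediate A, the time in which that stock, drained by its own step with nothing fed in, falls tenfold; D_B = 2.78 h is the same for intermediate B. D_A is longer, by a factor of 1.77, so we keep both steps and call neither the rate-limiting step.
- With W and V as ten to the powers −t/D_A and −t/D_B, the share not yet product is (D_A·W − D_B·V)/(D_A − D_B). When you come at 5.0 h, that is 20.1%, so we expect y = 79.9%.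
- At 80 min the share is 80.1%, so c(product) is below solubility, and we expect sat = 49.7%.
- Leave the solubility and the dissolution coefficient alone: neither enters this reckoning, and crystals are counted with product. We expect none as the best change, and yb = 79.9%.
- The forecast gives y = 79.3% (78% to 80.5%), sat = 45.7%, best = none and yb = 79.3%, holding that "solubility and dissolution coefficient cannot change it". Our y and sat lie above its values.
- The simulation gives y = 79.3%, sat = 45.7%, best = none and yb = 79.3%, with gains of 0 percentage points for delta and 0 points for zeta; the forecast stands. The limit of solubility makes no difference to y, but reading this flask at 4.49 h or 5.63 h moves y by 5 points.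
- The neighbouring flask is the same charge read at 3.0 h, which is 0.611 of D_A. The same two decade times give a share of 45.6% not yet product, hence 54.4% product. The simulated neighbour holds 53.0% product and crystals together, of which 12.4% is crystals.

(The constants used here were set for the occasion; no experiment stands behind them.)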